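**Plan**

- Cuts (labdane numbering; β is the face of the C10 methyl group): the C6 ester and the C16 protecting group; the C8–O/C7–H pair (epoxide opened by hydride); C12–C13 (allylic alkylation); C9–C11 (Claisen shift from a C7 alcohol); the C1 oxygen is put back; last, C3–C4 of ring A.
- Feature: C5 with its neighbour C4, the C8 methyl and the C9 oxygen are the stereocentre, isopropenyl group, ring methyl and ketone of (S)-carvone. A radical at C4 and an acryloyl group on C10, both on the α face of ring B, therefore lie six atoms apart and close ring A.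
- Forward: carvone is ring B; aldol, methylation and oxidation load C10; the radical cyclisation closes ring A; C1 is deoxygenated; an enone transposition and a Claisen shift attach C11–C12 to C9; C6 is oxidised; the C13–C16 unit is joined at C12; the C8 carbinol, the angelate and the free C16 alcohol come last.
- Stereochemistry: C5 from carvone; C10 by methylation anti to the isopropenyl group (cis ring fusion); C9 relayed from a 7β,8β-epoxide through C7–O by a suprafacial [3,3] shift; C6 by hydride attack on the β face; C8 by hydroxyl-directed epoxidation and hydride opening; C13 by the chiral ligand of a copper-catalysed allylic alkylation; the (Z)-alkene comes with angelic acid.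

Key step: step 6

Assumption: the SMILES is read as the cis-fused decalin (C5–H and C10–CH3 both β; 5R,6S,8R,9R,10S,13R), every bicyclic compound below has this fusion, and the TaniaPhos enantiomer of step 20 is the one whose sense of induction, checked on a model alkyl Grignard reagent, gives (R) at C13.

**Route**

Step 1
Reactants: 1 (S)-(+)-carvone; 2 acrolein
Product: 4 6-(1-hydroxyprop-2-en-1-yl)carvone (chain β, trans to the α isopropenyl group; both carbinol epimers), via lithium dienolate 3 (not isolated)
Conditions: LiN(iPr)2, THF, −78 °C; then 2, −78 °C; AcOH quench at −78 °C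
Reagents that add atoms: none
Why: Kinetic α′-deprotonation of carvone gives the cross-conjugated lithium dienolate, which undergoes aldol addition to the carbonyl carbon of acrolein anti to the isopropenyl group, and both new stereocentres are erased again in steps 3 and 5, so the epimer mixture is carried forward.

Step 2
Reactants: 4 6-(1-hydroxyprop-2-en-1-yl)carvone
Product: 5 tert-butyldimethylsilyl ether of 4
Conditions: TBSOTf, 2,6-lutidine, CH2Cl2, −78 °C
Reagents that add atoms: tert-butyldimethylsilyl trifluoromethanesulfonate, CC(C)(C)[Si](C)(C)OS(=O)(=O)C(F)(F)F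
Why: Silyl ether formation with a silyl triflate and a hindered pyridine base caps the aldol hydroxyl at low temperature without retro-aldol cleavage, so that the next enolisation meets no acidic OH.

Step 3
Reactants: 5 silyl ether; 6 iodomethane
Product: 8 6-methyl-6-[1-(tert-butyldimethylsilyloxy)allyl]carvone (methyl β and trans to isopropenyl, silyloxyallyl arm α and cis), via lithium enolate 7 (not isolated)
Conditions: LiN(iPr)2, THF, −78 → −40 °C; then 6, DMPU, −78 → −20 °C
Reagents that add atoms: none
Why: Enolate alkylation in which the remaining α′ hydrogen is removed and iodomethane attacks the enolate carbon on the β face, opposite the neighbouring isopropenyl group, which sets the quaternary carbon (later C10) with the methyl trans and the three-carbon arm cis to isopropenyl, as in the second alkylation of 6-substituted carvones.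

Step 4
Reactants: 8 methylated silyl ether
Product: 9 6-(1-hydroxyallyl)-6-methylcarvone (hydroxyallyl arm cis to isopropenyl)
Conditions: HF (48% aq.), MeCN, 0 °C → rt
Reagents that add atoms: none
Why: Acidic fluoride cleavage of the silyl ether avoids a free alkoxide, which could fragment by retro-aldol reaction at the new quaternary carbon.

Step 5
Reactants: 9 allylic alcohol
Product: 10 6-acryloyl-6-methylcarvone (acryloyl cis to isopropenyl)
Conditions: Dess–Martin periodinane, CH2Cl2, 0 °C → rt
Reagents that add atoms: none
Why: Dess–Martin oxidation of the secondary allylic alcohol under neutral conditions gives the non-enolisable β-diketone and removes the carbinol stereocentre, and the sensitive vinyl ketone is used at once.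

Step 6
Reactants: 10 6-acryloyl-6-methylcarvone
Product: 11 cis-fused 4,4,8,10-tetramethyl-octal-7-ene-1,9-dione (5β-H, 10β-CH3)
Conditions: Fe(acac)3 (30 mol%), PhSiH3 (2.5 equiv), EtOH/ethylene glycol 5:1, 60 °C, 0.02 M, degassed
Reagents that add atoms: none
Why: An iron hydride formed from Fe(acac)3 and PhSiH3 in ethanol transfers a hydrogen atom to the CH2 terminus of the isopropenyl group, which completes the gem-dimethyl group and leaves a tertiary radical at C4; this nucleophilic radical adds to the β-carbon (C3) of the acryloyl group, and the α-keto radical at C2 is reduced by divalent iron and protonated by the solvent. The closest known reaction is the Fe(acac)3/PhSiH3 reductive coupling of 1,1-disubstituted alkenes with enones (hydrogen-atom-transfer Giese addition), including its intramolecular 6-endo variants. Ring A closes 6-endo-trig through the new C3–C4 bond, since the 5-exo alternative would put the nucleophilic radical on the α-carbon C2 against the polarity of the enone. No stereocentre is created, because C4 carries two methyl groups, and the cis ring fusion follows from C5 (carvone) and C10 (step 3), whose radical and acceptor arms both sit on the α face. The step needs hydrogen-atom transfer to the electron-rich isopropenyl alkene in preference to the two electron-poor enone alkenes, which the polarity of the metal hydride should provide, and fast capture of the radical, which the six-atom spacing and high dilution should provide.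

Step 7
Reactants: 11 dione
Product: 13 C1 enol triflate (1-trifloxy-1,7-dien-9-one), via potassium enolate 12 (not isolated)
Conditions: KN(SiMe3)2, THF, −78 °C; then PhNTf2, −78 → 0 °C
Reagents that add atoms: N-phenylbis(trifluoromethanesulfonimide), O=S(=O)(N(c1ccccc1)S(=O)(=O)C(F)(F)F)C(F)(F)F
Why: Enol triflate formation singles out C1 for removal, because only the C1 carbonyl has α hydrogens (at C2), C9 lying between the quaternary C10 and the sp2 carbon C8.

Step 8
Reactants: 13 enol triflate
Product: 14 cis-fused 4,4,8,10-tetramethyl-octa-1,7-dien-9-one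
Conditions: Pd(OAc)2 (5 mol%), PPh3, Bu3N, HCO2H, DMF, 60 °C
Reagents that add atoms: none
Why: Palladium-catalysed formate reduction of the enol triflate (oxidative addition to zerovalent palladium, formate exchange, loss of CO2, C–H reductive elimination) replaces the C1 oxygen by hydrogen and does not touch the enone.

Step 9
Reactants: 14 dienone
Product: 15 cis-fused 4,4,8,10-tetramethyl-octal-7-en-9-one
Conditions: RhCl(PPh3)3 (5 mol%), H2 (1 atm), benzene/EtOH, rt
Reagents that add atoms: none
Why: Homogeneous hydrogenation with RhCl(PPh3)3 saturates the cis-disubstituted C1=C2 alkene and spares the trisubstituted, conjugated C7=C8 alkene, the selectivity known from the reduction of carvone to carvotanacetone.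

Step 10
Reactants: 15 enone
Product: 16 7β,8β-epoxy-9-one
Conditions: H2O2 (30% aq.), NaOH, MeOH, 0 °C
Reagents that add atoms: hydrogen peroxide, OO
Why: Weitz–Scheffer nucleophilic epoxidation in which hydroperoxide adds to C7 on the β face, away from ring A, whose C1 and C4 bonds both leave ring B on the α face (the same sense as in the epoxidation of carvone), and closure of the enolate on oxygen gives the 7β,8β-epoxide.

Step 11
Reactants: 16 epoxy ketone
Product: 18 cis-fused 4,4,8,10-tetramethyl-octal-8-en-7β-ol, via epoxy hydrazone 17 (not isolated)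
Conditions: N2H4·H2O, AcOH (cat.), MeOH, 0 °C → rt
Reagents that add atoms: none
Why: Wharton transposition in which the epoxy hydrazone opens to a vinyl diazene that loses N2, moving the alkene to C8=C9 and leaving the C7–O bond, and hence the 7β configuration, untouched.

Step 12
Reactants: 18 allylic alcohol; 19 triethyl orthoacetate
Product: 21 ethyl 13,14,15,16-tetranor-5β-labd-7-en-12-oate (C9 chain β, H9 α), via ketene acetal 20 (not isolated)
Conditions: 19 (excess), EtCO2H (cat.), 140 °C, EtOH distilled off
Reagents that add atoms: none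
Why: Johnson–Claisen rearrangement in which the ketene acetal on the 7β oxygen undergoes a suprafacial [3,3] shift that forms C9–C11 on the β face, so that H9 is α and the alkene returns to C7=C8.

Step 13
Reactants: 21 ester
Product: 22 ethyl 6-oxo-13,14,15,16-tetranor-5β-labd-7-en-12-oate
Conditions: CrO3, 3,5-dimethylpyrazole, CH2Cl2, −20 °C
Reagents that add atoms: chromium trioxide, O=[Cr](=O)=O
Why: Allylic oxidation with hexavalent chromium and 3,5-dimethylpyrazole converts the ring methylene next to the CH end of a trisubstituted alkene into the enone, as Δ5-steroids give 7-ketones, while the base-free medium leaves the epimerisable C5–H alone.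

Step 14
Reactants: 22 enone ester
Product: 23 ethyl 6α-hydroxy-13,14,15,16-tetranor-5β-labd-7-en-12-oate
Conditions: LiBH(s-Bu)3, THF, −78 °C
Reagents that add atoms: none
Why: 1,2-Reduction of the β,β-disubstituted enone by a bulky borohydride, in which hydride should reach C6 from the β face because ring A occupies the α face of ring B through C1 and C4, which gives the 6α-alcohol while the ester survives at −78 °C.

Step 15
Reactants: 23 allylic alcohol
Product: 24 6α-triethylsilyl ether of 23
Conditions: TESCl, imidazole, DMF, 0 °C → rt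
Reagents that add atoms: chlorotriethylsilane, CC[Si](CC)(CC)Cl
Why: Silyl protection of the allylic alcohol, needed because the next steps use hydride, an oxyphosphonium salt and a Grignard reagent, with a group that mild acid removes later in the presence of a primary tert-butyldiphenylsilyl ether.

Step 16
Reactants: 24 silyl ether ester
Product: 25 6α-(triethylsilyloxy)-13,14,15,16-tetranor-5β-labd-7-en-12-ol
Conditions: LiAlH4, Et2O, 0 °C
Reagents that add atoms: none
Why: Hydride reduction of the ester to the primary alcohol, to which the silyl ether and the trisubstituted alkene are inert.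

Step 17
Reactants: 25 primary alcohol
Product: 26 12-bromo-6α-(triethylsilyloxy)-13,14,15,16-tetranor-5β-labd-7-ene
Conditions: CBr4, PPh3, 2,6-lutidine, CH2Cl2, 0 °C
Reagents that add atoms: tetrabromomethane, BrC(Br)(Br)Br
Why: Appel bromination converts the unhindered primary alcohol into the bromide under buffered conditions that keep the triethylsilyl ether.

Step 18
Reactants: 27 (E)-but-2-ene-1,4-diol
Product: 28 (E)-4-(tert-butyldiphenylsilyloxy)but-2-en-1-ol
Conditions: 27 (3 equiv), TBDPSCl (1 equiv), imidazole, THF, 0 °C → rt
Reagents that add atoms: tert-butyl(chloro)diphenylsilane, CC(C)(C)[Si](Cl)(c1ccccc1)c1ccccc1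
Why: Statistical monosilylation of a symmetrical diol used in excess gives the mono ether, and the unreacted diol is washed out with water.

Step 19
Reactants: 28 mono silyl ether
Product: 29 (E)-4-(tert-butyldiphenylsilyloxy)but-2-enyl bromide
Conditions: CBr4, PPh3, CH2Cl2, 0 °C
Reagents that add atoms: tetrabromomethane, BrC(Br)(Br)Br
Why: Appel bromination of the primary allylic alcohol proceeds by direct displacement at the CH2 carbon and keeps the E geometry.

Step 20
Reactants: 26 C12 bromide; 29 allylic bromide
Product: 32 (13R)-16-(tert-butyldiphenylsilyloxy)-5β-labda-7,14-dien-6α-ol, via Grignard reagent 30 (not isolated), via triethylsilyl ether 31 (not isolated)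
Conditions: (a) Mg turnings, Et2O, rt; (b) added slowly to 29, CuBr·SMe2 (5 mol%), TaniaPhos (ferrocenyl diphosphine C43H39FeNP2, enantiomer giving 13R, 6 mol%), CH2Cl2, −78 °C; (c) crude product, PPTS, MeOH, 0 °C → rt
Reagents that add atoms: none
Why: Copper-catalysed asymmetric allylic alkylation of a Grignard reagent, in which the alkylcopper species attacks the γ-carbon of the allylic bromide (SN2′) to form C12–C13 and the vinyl group in one event, the chiral diphosphine on copper chooses the enantiotopic alkene face so that C13 is set by the ligand and not by the distant decalin, and mild acid methanolysis then removes the secondary triethylsilyl ether while the primary tert-butyldiphenylsilyl ether stays.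

Step 21
Reactants: 32 allylic alcohol
Product: 33 (13R)-7α,8α-epoxy-16-(tert-butyldiphenylsilyloxy)-5β-labd-14-en-6α-ol
Conditions: VO(acac)2 (5 mol%), t-BuOOH (decane), CH2Cl2, 0 °C → rt
Reagents that add atoms: tert-butyl hydroperoxide, CC(C)(C)OO
Why: Hydroxyl-directed vanadium-catalysed epoxidation, in which the peroxide bound to the vanadate ester of the 6α-hydroxyl is delivered to the same face of the C7=C8 alkene to give the 7α,8α-epoxide, while the unactivated terminal vinyl group does not react.

Step 22
Reactants: 33 epoxy alcohol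
Product: 34 (13R)-16-(tert-butyldiphenylsilyloxy)-5β-labd-14-ene-6α,8α-diol
Conditions: LiBHEt3, THF, 0 °C → rt
Reagents that add atoms: none
Why: Hydride opening of a trisubstituted epoxide, in which hydride attacks the secondary C7 with inversion and leaves the C8–O bond intact, so that C8 carries the α-hydroxyl and the β-methyl, and the cis arrangement of the C6 alkoxide and the epoxide rules out a Payne rearrangement.

Step 23
Reactants: 34 diol; 35 angelic acid
Product: 37 (13R)-6α-angeloyloxy-16-(tert-butyldiphenylsilyloxy)-5β-labd-14-en-8α-ol, via mixed anhydride 36 (not isolated)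
Conditions: 35, 2,4,6-trichlorobenzoyl chloride, Et3N, toluene, rt; then 34, toluene, 80 °C
Reagents that add atoms: none
Why: Yamaguchi esterification through the 2,4,6-trichlorobenzoic mixed anhydride, run without a nucleophilic amine catalyst so that the (Z)-alkene does not isomerise to the tiglate, acylates the secondary C6 hydroxyl and leaves the tertiary C8 hydroxyl free.

Step 24
Reactants: 37 silyl ether
Product: 38 CNP0177054.1, (5R,6S,8R,9R,10S,13R)-6α-angeloyloxy-5β-labd-14-ene-8α,16-diol
Conditions: HF·pyridine, THF/pyridine, 0 °C → rt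
Reagents that add atoms: none
Why: Fluoride cleavage of the primary silyl ether under buffered, weakly acidic conditions frees the C16 hydroxyl without acyl migration, angelate isomerisation or loss of the tertiary alcohol.

**Compound list**

1 | (S)-(+)-carvone | CC1=CC[C@@H](CC1=O)C(C)=C | starting material
2 | acrolein | C=CC=O | starting material
3 | lithium dienolate of carvone (α′-deprotonated) | [Li]OC1=C[C@@H](C(C)=C)CC=C1C | intermediate (not isolated)
4 | 6-(1-hydroxyprop-2-en-1-yl)carvone, chain trans to isopropenyl, carbinol epimers | O=C1[C@H](C(O)C=C)[C@@H](C(C)=C)CC=C1C | intermediate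
5 | tert-butyldimethylsilyl ether of 4 | O=C1[C@H](C(O[Si](C)(C)C(C)(C)C)C=C)[C@@H](C(C)=C)CC=C1C | intermediate
6 | iodomethane | CI | starting material
7 | lithium enolate of 5 | [Li]OC1=C(C(O[Si](C)(C)C(C)(C)C)C=C)[C@@H](C(C)=C)CC=C1C | intermediate (not isolated)
8 | 6-methyl-6-[1-(tert-butyldimethylsilyloxy)allyl]carvone, methyl trans to isopropenyl | O=C1[C@@](C)(C(O[Si](C)(C)C(C)(C)C)C=C)[C@@H](C(C)=C)CC=C1C | intermediate
9 | 6-(1-hydroxyallyl)-6-methylcarvone | O=C1[C@@](C)(C(O)C=C)[C@@H](C(C)=C)CC=C1C | intermediate
10 | 6-acryloyl-6-methylcarvone, acryloyl cis to isopropenyl | O=C1[C@@](C)(C(=O)C=C)[C@@H](C(C)=C)CC=C1C | intermediate (key-step precursor)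
11 | cis-fused 4,4,8,10-tetramethyl-octal-7-ene-1,9-dione | O=C1[C@@]2(C)C(=O)CCC(C)(C)[C@H]2CC=C1C | intermediate (key-step product)
12 | potassium C1 enolate of 11 | O=C1[C@@]2(C)C(O[K])=CCC(C)(C)[C@H]2CC=C1C | intermediate (not isolated)
13 | C1 enol triflate of 11 | O=C1[C@@]2(C)C(OS(=O)(=O)C(F)(F)F)=CCC(C)(C)[C@H]2CC=C1C | intermediate
14 | cis-fused 4,4,8,10-tetramethyl-octa-1,7-dien-9-one | O=C1[C@@]2(C)C=CCC(C)(C)[C@H]2CC=C1C | intermediate
15 | cis-fused 4,4,8,10-tetramethyl-octal-7-en-9-one | O=C1[C@@]2(C)CCCC(C)(C)[C@H]2CC=C1C | intermediate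
16 | 7β,8β-epoxy-9-one | O=C1[C@@]2(C)CCCC(C)(C)[C@H]2C[C@@H]3O[C@@]31C | intermediate
17 | hydrazone of 16 | NN=C1[C@@]2(C)CCCC(C)(C)[C@H]2C[C@@H]3O[C@@]31C | intermediate (not isolated)
18 | cis-fused 4,4,8,10-tetramethyl-octal-8-en-7β-ol | O[C@H]1C[C@@H]2C(C)(C)CCC[C@]2(C)C=C1C | intermediate
19 | triethyl orthoacetate | CCOC(C)(OCC)OCC | starting material
20 | ketene ethyl acetal of 18 | C=C(OCC)O[C@H]1C[C@@H]2C(C)(C)CCC[C@]2(C)C=C1C | intermediate (not isolated)
21 | ethyl 13,14,15,16-tetranor-5β-labd-7-en-12-oate | CCOC(=O)C[C@@H]1[C@@]2(C)CCCC(C)(C)[C@H]2CC=C1C | intermediate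
22 | ethyl 6-oxo-13,14,15,16-tetranor-5β-labd-7-en-12-oate | CCOC(=O)C[C@@H]1[C@@]2(C)CCCC(C)(C)[C@H]2C(=O)C=C1C | intermediate
23 | ethyl 6α-hydroxy-13,14,15,16-tetranor-5β-labd-7-en-12-oate | CCOC(=O)C[C@@H]1[C@@]2(C)CCCC(C)(C)[C@H]2[C@@H](O)C=C1C | intermediate
24 | ethyl 6α-(triethylsilyloxy)-13,14,15,16-tetranor-5β-labd-7-en-12-oate | CCOC(=O)C[C@@H]1[C@@]2(C)CCCC(C)(C)[C@H]2[C@@H](O[Si](CC)(CC)CC)C=C1C | intermediate
25 | 6α-(triethylsilyloxy)-13,14,15,16-tetranor-5β-labd-7-en-12-ol | OCC[C@@H]1[C@@]2(C)CCCC(C)(C)[C@H]2[C@@H](O[Si](CC)(CC)CC)C=C1C | intermediate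
26 | 12-bromo-6α-(triethylsilyloxy)-13,14,15,16-tetranor-5β-labd-7-ene | BrCC[C@@H]1[C@@]2(C)CCCC(C)(C)[C@H]2[C@@H](O[Si](CC)(CC)CC)C=C1C | intermediate
27 | (E)-but-2-ene-1,4-diol | OC/C=C/CO | starting material
28 | (E)-4-(tert-butyldiphenylsilyloxy)but-2-en-1-ol | OC/C=C/CO[Si](c1ccccc1)(c1ccccc1)C(C)(C)C | intermediate
29 | (E)-4-(tert-butyldiphenylsilyloxy)but-2-enyl bromide | BrC/C=C/CO[Si](c1ccccc1)(c1ccccc1)C(C)(C)C | intermediate
30 | C12 Grignard reagent from 26 | Br[Mg]CC[C@@H]1[C@@]2(C)CCCC(C)(C)[C@H]2[C@@H](O[Si](CC)(CC)CC)C=C1C | intermediate (not isolated)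
31 | (13R)-16-(tert-butyldiphenylsilyloxy)-6α-(triethylsilyloxy)-5β-labda-7,14-diene | C=C[C@H](CO[Si](c1ccccc1)(c1ccccc1)C(C)(C)C)CC[C@@H]1[C@@]2(C)CCCC(C)(C)[C@H]2[C@@H](O[Si](CC)(CC)CC)C=C1C | intermediate (not isolated)
32 | (13R)-16-(tert-butyldiphenylsilyloxy)-5β-labda-7,14-dien-6α-ol | C=C[C@H](CO[Si](c1ccccc1)(c1ccccc1)C(C)(C)C)CC[C@@H]1[C@@]2(C)CCCC(C)(C)[C@H]2[C@@H](O)C=C1C | intermediate
33 | (13R)-7α,8α-epoxy-16-(tert-butyldiphenylsilyloxy)-5β-labd-14-en-6α-ol | C=C[C@H](CO[Si](c1ccccc1)(c1ccccc1)C(C)(C)C)CC[C@@H]1[C@@]2(C)CCCC(C)(C)[C@H]2[C@@H](O)[C@H]3O[C@]31C | intermediate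
34 | (13R)-16-(tert-butyldiphenylsilyloxy)-5β-labd-14-ene-6α,8α-diol | C=C[C@H](CO[Si](c1ccccc1)(c1ccccc1)C(C)(C)C)CC[C@@H]1[C@@]2(C)CCCC(C)(C)[C@H]2[C@@H](O)C[C@@]1(C)O | intermediate
35 | angelic acid, (Z)-2-methylbut-2-enoic acid | C/C=C(/C)C(=O)O | starting material
36 | angelic 2,4,6-trichlorobenzoic anhydride | C/C=C(/C)C(=O)OC(=O)c1c(Cl)cc(Cl)cc1Cl | intermediate (not isolated)
37 | (13R)-6α-angeloyloxy-16-(tert-butyldiphenylsilyloxy)-5β-labd-14-en-8α-ol | C=C[C@H](CO[Si](c1ccccc1)(c1ccccc1)C(C)(C)C)CC[C@@H]1[C@@]2(C)CCCC(C)(C)[C@H]2[C@@H](OC(=O)/C(C)=C\C)C[C@@]1(C)O | intermediate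
38 | CNP0177054.1, (5R,6S,8R,9R,10S,13R)-6α-angeloyloxy-5β-labd-14-ene-8α,16-diol | C=C[C@H](CO)CC[C@@H]1[C@@]2(C)CCCC(C)(C)[C@H]2[C@@H](OC(=O)/C(C)=C\C)C[C@@]1(C)O | target

**Step count and risks**

Total: 24 steps (22 on the main line, 2 for allylic bromide 29). Longest linear sequence: 22 steps from (S)-carvone (steps 1–17 and 20–24).

Steps most likely to fail:

1. Step 20. Grignard formation may stall or give homocoupling, direct (α) substitution may compete with γ-attack, and enantiofacial control at C13 may be insufficient on a substrate whose C13 epimers would be hard to separate. The fallback builds C13 on the decalin side chain by enamine catalysis. It sets out from bromide 26, which is displaced by LiCH2CN (THF, −78 °C) to give the C14 nitrile F1. Reduction with (i-Bu)2AlH gives the aldehyde F2. Enamine-catalysed α-hydroxymethylation with aqueous formaldehyde and a diarylprolinol silyl ether sets C13 and gives the β-hydroxy aldehyde F3. Silylation (TBDPSCl, imidazole) gives the silyloxymethyl aldehyde F4. Wittig methylenation (Ph3P=CH2, THF, −78 °C) turns the formyl group into the vinyl group and arrives at 31, which is methanolysed to 32 as in step 20.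

2. Step 14. Hydride may be delivered to the α face (poor facial selectivity), and the resulting C6 epimer would direct the epoxidation of step 21 to the wrong face. The fallback inverts C6 after the reduction. It sets out from enone 22, which is reduced as before, and the 6β-alcohol F5 is taken on. Mitsunobu esterification (PPh3, DIAD, 4-nitrobenzoic acid, toluene) inverts C6 and gives the 6α 4-nitrobenzoate F6. Ethanolysis (K2CO3, EtOH) of the aryl ester returns alcohol 23.

3. Step 11. Condensation of hydrazine with the C9 carbonyl may be slow, since it lies between the quaternary C10 and the fully substituted epoxide carbon C8, so that epoxide opening by hydrazine and over-reduction compete. The fallback replaces the hydrazone route by a radical epoxide fragmentation. It sets out from epoxy ketone 16, which is reduced (NaBH4, MeOH) to the epoxy alcohol F7. This is converted into the S-methyl xanthate F8 (NaH, CS2, MeI). Treatment with Bu3SnH and AIBN in refluxing benzene generates the C9 radical, which opens the adjacent epoxide to the C8=C9 alkene and a C7 oxygen radical; hydrogen abstraction gives allylic alcohol 18 with the C7 configuration intact.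

Further compounds
F1 | step 20 | 14-nitrile, 6α-(triethylsilyloxy)-15,16-dinor-5β-labd-7-ene-14-nitrile | N#CCCC[C@@H]1[C@@]2(C)CCCC(C)(C)[C@H]2[C@@H](O[Si](CC)(CC)CC)C=C1C
F2 | step 20 | 14-aldehyde, 6α-(triethylsilyloxy)-15,16-dinor-5β-labd-7-en-14-al | O=CCCC[C@@H]1[C@@]2(C)CCCC(C)(C)[C@H]2[C@@H](O[Si](CC)(CC)CC)C=C1C
F3 | step 20 | (13S)-13-(hydroxymethyl) aldehyde, 16-hydroxy-6α-(triethylsilyloxy)-15-nor-5β-labd-7-en-14-al | O=C[C@H](CO)CC[C@@H]1[C@@]2(C)CCCC(C)(C)[C@H]2[C@@H](O[Si](CC)(CC)CC)C=C1C
F4 | step 20 | (13S)-16-(tert-butyldiphenylsilyloxy)-6α-(triethylsilyloxy)-15-nor-5β-labd-7-en-14-al | O=C[C@H](CO[Si](c1ccccc1)(c1ccccc1)C(C)(C)C)CC[C@@H]1[C@@]2(C)CCCC(C)(C)[C@H]2[C@@H](O[Si](CC)(CC)CC)C=C1C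
F5 | step 14 | ethyl 6β-hydroxy-13,14,15,16-tetranor-5β-labd-7-en-12-oate | CCOC(=O)C[C@@H]1[C@@]2(C)CCCC(C)(C)[C@H]2[C@H](O)C=C1C
F6 | step 14 | ethyl 6α-(4-nitrobenzoyloxy)-13,14,15,16-tetranor-5β-labd-7-en-12-oate | CCOC(=O)C[C@@H]1[C@@]2(C)CCCC(C)(C)[C@H]2[C@@H](OC(=O)c3ccc(cc3)[N+](=O)[O-])C=C1C
F7 | step 11 | 7β,8β-epoxy-9-ol (C9 epimers) from 16 | OC1[C@@]2(C)CCCC(C)(C)[C@H]2C[C@@H]3O[C@@]31C
F8 | step 11 | O-(7β,8β-epoxy-9-yl) S-methyl xanthate | CSC(=S)OC1[C@@]2(C)CCCC(C)(C)[C@H]2C[C@@H]3O[C@@]31C
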